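**Retrosynthetic overview**
1. Target ⇒ the isopropenyl group is unveiled last by dehydration of a C7 2‑hydroxyprop‑2‑yl group; the tiglate comes from acylation of the 3α‑OH; the senecioate comes from α‑acyloxylation of a C8=C9 silyl enol ether.
2. The C8=C9 enol ether and the trans ring fusion ⇒ Li/NH3 reduction of a Δ9(10)‑8‑enone; the C7 side chain ⇒ α′‑aldol addition to acetone.
3. 3α‑OH/4β‑Me ⇒ hydroboration of a C3=C4 alkene from the face opposite the angular methyl.
4. Dienone 4 ⇒ a new organocatalytic asymmetric deconjugative Michael/aldol (Robinson) annulation of achiral 2,3‑dimethylcyclohex‑2‑enone with methyl vinyl ketone, which sets the quaternary C5 first.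
5. Ring order: ring A is bought (compound 1), ring B is closed in step 1; every later stereocentre is substrate‑controlled from C5.

Assumption: 2,3‑dimethylcyclohex‑2‑en‑1‑one (1) is bought as such; locants C1–C15 in the text follow eremophilane numbering (C4 and C5 bear the methyls, C7 the three‑carbon side chain, C8 the ketone, C9 the senecioate, C10 the ring‑fusion CH), α/β mean the face opposite to/the same as the C5 methyl, and formal names use naphthalene numbering.

**Route**

Step 1
Reactants: 1 2,3-dimethylcyclohex-2-en-1-one; 2 but-3-en-2-one (methyl vinyl ketone)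
Product: 4 (4aR)-4a,5-dimethyl-4,4a,7,8-tetrahydronaphthalen-2(3H)-one, via Michael adduct 3 (not isolated)
Conditions: 1-(trans-2-aminocyclohexyl)-3-[3,5-bis(trifluoromethyl)phenyl]thiourea (20 mol%, the enantiomer leading to (4aR)-4 being chosen by trial), 4-nitrobenzoic acid (20 mol%), PhMe, 25 °C; then KOH, MeOH, 50 °C
Reagents that add atoms: none
Why: Proposed new method: the primary amine condenses with 1 and the conjugated ketimine tautomerises to the N–H linear dienamine (2-amino-1,3-diene), which attacks thiourea-bound 2 through its α-carbon in a six-membered aza-ene transition state with internal N–H transfer (a geometry open to the α-carbon but not to the γ-carbon, and favoured over the less substituted α′-enamine as in d'Angelo additions), so that the C5–C6 bond and the quaternary C5 stereocentre are set by the catalyst and the C3=C4 bond is left out of conjugation; hydrolysis gives 3, and KOH closes ring B by intramolecular aldol condensation (Robinson annulation); closest known reactions are the d'Angelo chiral-imine Michael addition of 2-alkylcyclanones, its primary amine–thiourea catalytic variants, and base-mediated α-alkylation of cyclohexenone dienolates, none of which has been run catalytically and enantioselectively on a 2,3-dialkylcyclohexenone.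

Step 2
Reactants: 4 (4aR)-4a,5-dimethyl-4,4a,7,8-tetrahydronaphthalen-2(3H)-one
Product: 6 (4aR,5R,6R)-6-hydroxy-4a,5-dimethyl-4,4a,5,6,7,8-hexahydronaphthalen-2(3H)-one, via alkylborane 5 (not isolated)
Conditions: BH3·THF (1.05 equiv), THF, −30 → 0 °C; MeOH; then pH 7 phosphate buffer, 30% H2O2, 0 → 20 °C
Reagents that add atoms: hydrogen peroxide, OO
Why: Brown hydroboration–oxidation, in which borane adds syn across the isolated trisubstituted C3=C4 bond from the α-face opposite the pseudo-axial C5 methyl (boron on C3, hydrogen on C4, hence 3α-OH and 4β-Me after oxidation with retention), alkene hydroboration being faster than reduction of the conjugated, β,β-disubstituted carbonyl, and buffered peroxide avoiding Weitz–Scheffer epoxidation of the enone.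

Step 3
Reactants: 6 (4aR,5R,6R)-6-hydroxy-4a,5-dimethyl-4,4a,5,6,7,8-hexahydronaphthalen-2(3H)-one; 7 acetone
Product: 9 (3S,4aR,5R,6R)-6-hydroxy-3-(2-hydroxypropan-2-yl)-4a,5-dimethyl-4,4a,5,6,7,8-hexahydronaphthalen-2(3H)-one, via dilithium dienolate alkoxide 8 (not isolated)
Conditions: LiN(iPr)2 (2.2 equiv), THF, −78 °C; 7, −78 °C; AcOH quench at −78 °C
Reagents that add atoms: none
Why: Directed aldol addition of the kinetic cross-conjugated α′-lithium enolate (the C3 hydroxyl rides along as its lithium alkoxide) to acetone, the electrophile entering C7 from the α-face away from the 1,3-related axial C5 methyl to give the equatorial side chain, which is also the thermodynamic epimer.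

Step 4
Reactants: 9 (3S,4aR,5R,6R)-6-hydroxy-3-(2-hydroxypropan-2-yl)-4a,5-dimethyl-4,4a,5,6,7,8-hexahydronaphthalen-2(3H)-one
Product: 11 trimethyl({(3S,4aS,5R,6R,8aS)-4a,5-dimethyl-6-[(trimethylsilyl)oxy]-3-{2-[(trimethylsilyl)oxy]propan-2-yl}-3,4,4a,5,6,7,8,8a-octahydronaphthalen-2-yl}oxy)silane, via dilithium enolate alkoxide 10 (not isolated)
Conditions: Li, NH3(l)/THF, −78 °C, 20 min; isoprene; NH3 evaporated; Me3SiCl, Et3N, DMAP (cat.), THF, −78 → 20 °C; filtered and used crude
Reagents that add atoms: chlorotrimethylsilane, C[Si](C)(C)Cl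
Why: Birch-type dissolving-metal reduction of the enone with Stork trapping of the enolate, in which protonation of the β-carbanion (by a hydroxyl of the substrate) gives the more stable trans ring fusion (10α-H) and a lithium enolate fixed at C8=C9, which is O-silylated together with both hydroxyls.

Step 5
Reactants: 11 trimethyl({(3S,4aS,5R,6R,8aS)-4a,5-dimethyl-6-[(trimethylsilyl)oxy]-3-{2-[(trimethylsilyl)oxy]propan-2-yl}-3,4,4a,5,6,7,8,8a-octahydronaphthalen-2-yl}oxy)silane; 12 3-methylbut-2-enoic acid (senecioic acid)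
Product: 14 (1S,3S,4aR,5R,6R,8aR)-6-hydroxy-3-(2-hydroxypropan-2-yl)-4a,5-dimethyl-2-oxodecahydronaphthalen-1-yl 3-methylbut-2-enoate, via bis(trimethylsilyl) ether 13 (not isolated)
Conditions: Pb(OAc)4 and 12 (PhMe, AcOH stripped in vacuo) to give Pb(O2CCH=CMe2)4; then 11, CH2Cl2, −20 → 20 °C; then citric acid, MeOH, 20 °C
Reagents that add atoms: none
Why: Rubottom-type lead tetracarboxylate oxidation of a silyl enol ether, in which plumbation at C9 and acyloxy transfer give the α-acyloxy ketone regiospecifically, the ester ending equatorial (9α) because the β-face is screened by the syn-axial C5 methyl and C9 can epimerise to this more stable isomer, while acidic methanol removes the two silyl ethers.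

Step 6
Reactants: 14 (1S,3S,4aR,5R,6R,8aR)-6-hydroxy-3-(2-hydroxypropan-2-yl)-4a,5-dimethyl-2-oxodecahydronaphthalen-1-yl 3-methylbut-2-enoate; 15 (2E)-2-methylbut-2-enoyl chloride (tigloyl chloride)
Product: 16 (1S,3S,4aR,5R,6R,8aR)-3-(2-hydroxypropan-2-yl)-4a,5-dimethyl-6-{[(2E)-2-methylbut-2-enoyl]oxy}-2-oxodecahydronaphthalen-1-yl 3-methylbut-2-enoate
Conditions: pyridine, DMAP (cat.), CH2Cl2, 0 → 20 °C
Reagents that add atoms: none
Why: DMAP-catalysed O-acylation (nucleophilic catalysis), in which only the secondary equatorial C3 hydroxyl reacts because the tertiary carbinol is inert under these conditions, and the E geometry of the tigloyl unit is kept.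

Step 7
Reactants: 16 (1S,3S,4aR,5R,6R,8aR)-3-(2-hydroxypropan-2-yl)-4a,5-dimethyl-6-{[(2E)-2-methylbut-2-enoyl]oxy}-2-oxodecahydronaphthalen-1-yl 3-methylbut-2-enoate
Product: 17 (1S,3S,4aR,5R,6R,8aR)-4a,5-dimethyl-6-{[(2E)-2-methylbut-2-enoyl]oxy}-2-oxo-3-(prop-1-en-2-yl)decahydronaphthalen-1-yl 3-methylbut-2-enoate (CNP0375730.3)
Conditions: SOCl2, pyridine, CH2Cl2, −40 → 0 °C
Reagents that add atoms: none
Why: Kinetic dehydration of the tertiary alcohol through its chlorosulfite (E2 with pyridine), in which a methyl proton is removed in preference to the axial C7–H (screened by the syn-axial C5 methyl, and leading to a strained tetrasubstituted enone), so the base-sensitive α-isopropenyl ketone appears only in the last step and C7 keeps its configuration.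

**Compound list**
1 | 2,3-dimethylcyclohex-2-en-1-one | CC1=C(C)C(=O)CCC1 | starting material
2 | but-3-en-2-one (methyl vinyl ketone) | CC(=O)C=C | starting material
3 | (2R)-2,3-dimethyl-2-(3-oxobutyl)cyclohex-3-en-1-one (not isolated) | CC(=O)CC[C@]1(C)C(C)=CCCC1=O | intermediate
4 | (4aR)-4a,5-dimethyl-4,4a,7,8-tetrahydronaphthalen-2(3H)-one | O=C1CC[C@]2(C)C(C)=CCCC2=C1 | intermediate
5 | (4aR,5S,6R)-6-boranyl-4a,5-dimethyl-4,4a,5,6,7,8-hexahydronaphthalen-2(3H)-one (not isolated) | O=C1CC[C@]2(C)[C@@H](C)[C@H](B)CCC2=C1 | intermediate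
6 | (4aR,5R,6R)-6-hydroxy-4a,5-dimethyl-4,4a,5,6,7,8-hexahydronaphthalen-2(3H)-one | O=C1CC[C@]2(C)[C@@H](C)[C@H](O)CCC2=C1 | intermediate
7 | acetone | CC(C)=O | starting material
8 | dilithium (4aR,5R,6R)-4a,5-dimethyl-4,4a,5,6,7,8-hexahydronaphthalene-2,6-bis(olate) (not isolated) | [Li]OC1=CC[C@]2(C)[C@@H](C)[C@H](O[Li])CCC2=C1 | intermediate
9 | (3S,4aR,5R,6R)-6-hydroxy-3-(2-hydroxypropan-2-yl)-4a,5-dimethyl-4,4a,5,6,7,8-hexahydronaphthalen-2(3H)-one | CC(C)(O)[C@@H]1C[C@]2(C)[C@@H](C)[C@H](O)CCC2=CC1=O | intermediate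
10 | dilithium (3S,4aS,5R,6R,8aS)-3-(2-hydroxypropan-2-yl)-4a,5-dimethyl-3,4,4a,5,6,7,8,8a-octahydronaphthalene-2,6-bis(olate) (not isolated) | CC(C)(O)[C@@H]1C[C@]2(C)[C@@H](C)[C@H](O[Li])CC[C@H]2C=C1O[Li] | intermediate
11 | trimethyl({(3S,4aS,5R,6R,8aS)-4a,5-dimethyl-6-[(trimethylsilyl)oxy]-3-{2-[(trimethylsilyl)oxy]propan-2-yl}-3,4,4a,5,6,7,8,8a-octahydronaphthalen-2-yl}oxy)silane | C[Si](C)(C)OC(C)(C)[C@@H]1C[C@]2(C)[C@@H](C)[C@H](O[Si](C)(C)C)CC[C@H]2C=C1O[Si](C)(C)C | intermediate
12 | 3-methylbut-2-enoic acid (senecioic acid) | CC(C)=CC(=O)O | starting material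
13 | (1S,3S,4aR,5R,6R,8aR)-4a,5-dimethyl-2-oxo-6-[(trimethylsilyl)oxy]-3-{2-[(trimethylsilyl)oxy]propan-2-yl}decahydronaphthalen-1-yl 3-methylbut-2-enoate (not isolated) | C[Si](C)(C)OC(C)(C)[C@@H]1C[C@]2(C)[C@@H](C)[C@H](O[Si](C)(C)C)CC[C@H]2[C@H](OC(=O)C=C(C)C)C1=O | intermediate
14 | (1S,3S,4aR,5R,6R,8aR)-6-hydroxy-3-(2-hydroxypropan-2-yl)-4a,5-dimethyl-2-oxodecahydronaphthalen-1-yl 3-methylbut-2-enoate | CC(C)(O)[C@@H]1C[C@]2(C)[C@@H](C)[C@H](O)CC[C@H]2[C@H](OC(=O)C=C(C)C)C1=O | intermediate
15 | (2E)-2-methylbut-2-enoyl chloride (tigloyl chloride) | C/C=C(\C)C(=O)Cl | starting material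
16 | (1S,3S,4aR,5R,6R,8aR)-3-(2-hydroxypropan-2-yl)-4a,5-dimethyl-6-{[(2E)-2-methylbut-2-enoyl]oxy}-2-oxodecahydronaphthalen-1-yl 3-methylbut-2-enoate | CC(C)(O)[C@@H]1C[C@]2(C)[C@@H](C)[C@H](OC(=O)/C(C)=C/C)CC[C@H]2[C@H](OC(=O)C=C(C)C)C1=O | intermediate
17 | (1S,3S,4aR,5R,6R,8aR)-4a,5-dimethyl-6-{[(2E)-2-methylbut-2-enoyl]oxy}-2-oxo-3-(prop-1-en-2-yl)decahydronaphthalen-1-yl 3-methylbut-2-enoate | C=C(C)[C@@H]1C[C@]2(C)[C@@H](C)[C@H](OC(=O)/C(C)=C/C)CC[C@H]2[C@H](OC(=O)C=C(C)C)C1=O | target

**Step count:** 7 steps in total; longest linear sequence 7 steps (1 + 2 → 17).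

**The three steps most likely to fail**

Step 1 (the new annulation). The risks are attack through the γ- or α′-carbon of the dienamine instead of the α-carbon, slow turnover at a quaternary centre, and modest enantioselectivity. The sense of induction of the catalyst is not predicted with confidence; the enantiomer that furnishes the (4aR) product is the one used. The fallback uses known chemistry, sets out from 2 and comes back to the route at 4. Compound 2 is added (Et3N cat.) to purchased 2-methylcyclohexane-1,3-dione F1 to give the triketone F2. L-Proline in DMSO converts this, by the Hajos–Parrish–Eder–Sauer–Wiechert aldol condensation, into the (S)-Wieland–Miescher ketone F3, which carries the same quaternary centre. Ph3P=CH2 (from Ph3PCH3Br and KOt-Bu, THF) methylenates only the saturated carbonyl to give the methylidene enone F4. RhCl3·3H2O (cat., EtOH, reflux) then moves the exocyclic double bond into the ring, where C3=C4 is the only position open next to the quaternary carbon, to give 4.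

Step 2 (chemoselectivity). Borane may also reduce the enone carbonyl to the allylic alcohol. The fallback sets out from 4 and comes back at 6. The carbonyl is masked as the 1,3-dithiolane F5 (ethane-1,2-dithiol, BF3·OEt2, no double-bond shift). In F5, C9 is flanked by the spiro centre, so BH3·SMe2 followed by Me3NO oxidation should touch only C3=C4 and give the hydroxy dithiolane F6. MeI and NaHCO3 in aqueous MeCN then release 6.

Step 7 (regiochemistry of the dehydration). Loss of the C7 proton would give the conjugated isopropylidene isomer. The fallback sets out from 6 and comes back at 17; it brings the alkene in as such instead of by dehydration. Compound 6 is silylated (TBSCl, imidazole) to the silyl ether F7. Its α′-lithium enolate (LiN(SiMe3)2, THF, −78 °C) is coupled with 2-bromopropene under zerovalent palladium catalysis (Pd2(dba)3, P(t-Bu)3) to give the isopropenyl enone F8. Li/NH3 (t-BuOH, 1 equiv) then Me3SiCl gives the silyl enol ether F9. The lead carboxylate oxidation of step 5 (methanol work-up) gives the keto ester F10, HF·pyridine frees the alcohol F11, and 15 with pyridine and DMAP gives 17.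

**Further compounds**
F1 | step 1 | 2-methylcyclohexane-1,3-dione (purchased) | CC1C(=O)CCCC1=O
F2 | step 1 | 2-methyl-2-(3-oxobutyl)cyclohexane-1,3-dione | CC(=O)CCC1(C)C(=O)CCCC1=O
F3 | step 1 | (8aS)-8a-methyl-3,4,8,8a-tetrahydronaphthalene-1,6(2H,7H)-dione | O=C1CC[C@]2(C)C(=O)CCCC2=C1
F4 | step 1 | (4aR)-4a-methyl-5-methylidene-4,4a,5,6,7,8-hexahydronaphthalen-2(3H)-one | O=C1CC[C@]2(C)C(=C)CCCC2=C1
F5 | step 2 | 1,3-dithiolane of 4: (4a'R)-4a',5'-dimethyl-4',4a',7',8'-tetrahydro-3'H-spiro[[1,3]dithiolane-2,2'-naphthalene] | S1CCSC13CC[C@]2(C)C(C)=CCCC2=C3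
F6 | step 2 | 1,3-dithiolane of 6: (4a'R,5'R,6'R)-4a',5'-dimethyl-4',4a',5',6',7',8'-hexahydro-3'H-spiro[[1,3]dithiolane-2,2'-naphthalen]-6'-ol | S1CCSC13CC[C@]2(C)[C@@H](C)[C@H](O)CCC2=C3
F7 | step 7 | (4aR,5R,6R)-6-{[tert-butyl(dimethyl)silyl]oxy}-4a,5-dimethyl-4,4a,5,6,7,8-hexahydronaphthalen-2(3H)-one | O=C1CC[C@]2(C)[C@@H](C)[C@H](O[Si](C)(C)C(C)(C)C)CCC2=C1
F8 | step 7 | (3S,4aR,5R,6R)-6-{[tert-butyl(dimethyl)silyl]oxy}-4a,5-dimethyl-3-(prop-1-en-2-yl)-4,4a,5,6,7,8-hexahydronaphthalen-2(3H)-one | C=C(C)[C@@H]1C[C@]2(C)[C@@H](C)[C@H](O[Si](C)(C)C(C)(C)C)CCC2=CC1=O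
F9 | step 7 | {[(3S,4aS,5R,6R,8aS)-6-{[tert-butyl(dimethyl)silyl]oxy}-4a,5-dimethyl-3-(prop-1-en-2-yl)-3,4,4a,5,6,7,8,8a-octahydronaphthalen-2-yl]oxy}(trimethyl)silane | C=C(C)[C@@H]1C[C@]2(C)[C@@H](C)[C@H](O[Si](C)(C)C(C)(C)C)CC[C@H]2C=C1O[Si](C)(C)C
F10 | step 7 | (1S,3S,4aR,5R,6R,8aR)-6-{[tert-butyl(dimethyl)silyl]oxy}-4a,5-dimethyl-2-oxo-3-(prop-1-en-2-yl)decahydronaphthalen-1-yl 3-methylbut-2-enoate | C=C(C)[C@@H]1C[C@]2(C)[C@@H](C)[C@H](O[Si](C)(C)C(C)(C)C)CC[C@H]2[C@H](OC(=O)C=C(C)C)C1=O
F11 | step 7 | (1S,3S,4aR,5R,6R,8aR)-6-hydroxy-4a,5-dimethyl-2-oxo-3-(prop-1-en-2-yl)decahydronaphthalen-1-yl 3-methylbut-2-enoate | C=C(C)[C@@H]1C[C@]2(C)[C@@H](C)[C@H](O)CC[C@H]2[C@H](OC(=O)C=C(C)C)C1=O
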